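**Retrosynthetic overview**
- The target comes from the tetra-MOM benzofuran by acetal solvolysis. The furan is the only ring built, and it is closed second to last by cyclodehydration of an o-hydroxybenzyl aryl ketone.
- The ketone comes from a β-keto ester. The C2–C3 bond is made by an intermolecular ester-enolate aldol addition of a ring A arylacetate (fragment A) to a ring B benzaldehyde (fragment B), followed by oxidation and deallylative decarboxylation.
- Fragment B comes from methyl 3,5-dihydroxybenzoate: MOM protection, reduction, 2,6-dibromination, two Br/Li exchange–prenylation rounds, then oxidation to the aldehyde.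
- Fragment A comes from 2,4,6-trihydroxybenzaldehyde: 4-O-prenyl ether, aromatic Claisen shift (symmetric, para position blocked) to the 1,1-dimethylallyl group, selective MOM protection, allyl on the future furan oxygen, then one-carbon homologation.
- Both benzene rings are bought, so the ring order is simply the furan ring in step 20.

**Assumption:** the target SMILES holds no stereocentre and no stereogenic double bond, so the compound is achiral and no enantioselective step is needed.

**Abbreviations**
- MOM = CH2OCH3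
- TIPS = Si(iPr)3
- ArA = 2-(allyloxy)-4,6-bis(methoxymethoxy)-3-(2-methylbut-3-en-2-yl)phenyl
- ArB = 3,5-bis(methoxymethoxy)-2,6-bis(3-methylbut-2-en-1-yl)phenyl

## Route

**Step 1**
Reactants: 1 methyl 3,5-dihydroxybenzoate
Product: 2 methyl 3,5-bis(methoxymethoxy)benzoate
Conditions: MOMCl (2.5 equiv), K2CO3, acetone, 0 °C → rt
Reagents that add atoms: chloromethyl methyl ether, COCCl
Why: Williamson-type O-alkylation caps both phenols as MOM acetals, which survive hydride, organolithium and enolate chemistry and leave under mild acid at the end.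

**Step 2**
Reactants: 2 methyl 3,5-bis(methoxymethoxy)benzoate
Product: 3 [3,5-bis(methoxymethoxy)phenyl]methanol
Conditions: LiAlH4, THF, 0 °C
Reagents that add atoms: none
Why: Hydride reduction of the ester gives the benzylic alcohol, and aryl MOM ethers are inert to LiAlH4.

**Step 3**
Reactants: 3 [3,5-bis(methoxymethoxy)phenyl]methanol
Product: 4 [2,6-dibromo-3,5-bis(methoxymethoxy)phenyl]methanol
Conditions: NBS (2.05 equiv), MeCN, 0 °C → rt
Reagents that add atoms: N-bromosuccinimide, O=C1CCC(=O)N1Br
Why: In this electrophilic aromatic bromination C2 and C6 are each para to one OMOM and ortho to the other, while C4 is squeezed between two OMOM groups, so two equivalents give the 2,6-dibromide, as is usual for 3,5-dialkoxybenzyl alcohols.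

**Step 4**
Reactants: 4 [2,6-dibromo-3,5-bis(methoxymethoxy)phenyl]methanol
Product: 5 {[2,6-dibromo-3,5-bis(methoxymethoxy)phenyl]methoxy}triisopropylsilane
Conditions: TIPSCl, imidazole, DMF, rt
Reagents that add atoms: chlorotriisopropylsilane, CC(C)[Si](Cl)(C(C)C)C(C)C
Why: Silyl protection of the primary alcohol uses the bulky TIPS group because it does not migrate from oxygen to an ortho carbanion (retro-Brook shift) in the next two steps.

**Step 5**
Reactants: 5 {[2,6-dibromo-3,5-bis(methoxymethoxy)phenyl]methoxy}triisopropylsilane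
Product: 7 {[2-bromo-3,5-bis(methoxymethoxy)-6-(3-methylbut-2-en-1-yl)phenyl]methoxy}triisopropylsilane, via aryllithium 6 (not isolated)
Conditions: n-BuLi (1.05 equiv), THF, −78 °C; prenyl bromide (1.3 equiv), −78 → 0 °C
Reagents that add atoms: prenyl bromide, CC(C)=CCBr
Why: Bromine–lithium exchange at −78 °C outruns any deprotonation, and the OMOM-chelated aryllithium attacks the unhindered primary end of prenyl bromide in an SN2 allylation to give the linear prenyl group.

**Step 6**
Reactants: 7 {[2-bromo-3,5-bis(methoxymethoxy)-6-(3-methylbut-2-en-1-yl)phenyl]methoxy}triisopropylsilane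
Product: 9 {[3,5-bis(methoxymethoxy)-2,6-bis(3-methylbut-2-en-1-yl)phenyl]methoxy}triisopropylsilane, via aryllithium 8 (not isolated)
Conditions: n-BuLi (1.1 equiv), THF, −78 °C; prenyl bromide (1.3 equiv), −78 → 0 °C
Reagents that add atoms: prenyl bromide, CC(C)=CCBr
Why: A second bromine–lithium exchange and SN2 allylation, run as a separate step, avoids a dilithio species and gives clean control of the second prenylation.

**Step 7**
Reactants: 9 {[3,5-bis(methoxymethoxy)-2,6-bis(3-methylbut-2-en-1-yl)phenyl]methoxy}triisopropylsilane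
Product: 10 [3,5-bis(methoxymethoxy)-2,6-bis(3-methylbut-2-en-1-yl)phenyl]methanol
Conditions: Bu4NF, THF, rt
Reagents that add atoms: none
Why: Fluoride desilylation frees the primary alcohol without touching the MOM ethers or the alkenes.

**Step 8**
Reactants: 10 [3,5-bis(methoxymethoxy)-2,6-bis(3-methylbut-2-en-1-yl)phenyl]methanol
Product: 11 3,5-bis(methoxymethoxy)-2,6-bis(3-methylbut-2-en-1-yl)benzaldehyde (fragment B)
Conditions: Dess–Martin periodinane, CH2Cl2, rt
Reagents that add atoms: none
Why: Dess–Martin oxidation handles hindered benzylic alcohols and leaves trisubstituted alkenes and electron-rich arenes alone.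

**Step 9**
Reactants: 12 2,4,6-trihydroxybenzaldehyde
Product: 13 2,6-dihydroxy-4-[(3-methylbut-2-en-1-yl)oxy]benzaldehyde
Conditions: prenyl bromide (1.0 equiv), K2CO3 (1.05 equiv), acetone, reflux
Reagents that add atoms: prenyl bromide, CC(C)=CCBr
Why: Williamson etherification is selective for the 4-OH, which is the most acidic phenol and the only one not held in a hydrogen bond to the formyl group.

**Step 10**
Reactants: 13 2,6-dihydroxy-4-[(3-methylbut-2-en-1-yl)oxy]benzaldehyde
Product: 15 2,4,6-trihydroxy-3-(2-methylbut-3-en-2-yl)benzaldehyde, via ortho-dienone 14 (not isolated)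
Conditions: EtOH/H2O 4:1, sealed tube, 130 °C, Ar
Reagents that add atoms: none
Why: In this water-accelerated aromatic Claisen [3,3] shift the two ortho carbons are equivalent by symmetry and the para carbon is blocked by CHO, so only one product can form, allyl inversion delivers the 1,1-dimethylallyl group, and the transient stereocentre of 14 is lost on enolisation.

**Step 11**
Reactants: 15 2,4,6-trihydroxy-3-(2-methylbut-3-en-2-yl)benzaldehyde
Product: 16 2-hydroxy-4,6-bis(methoxymethoxy)-3-(2-methylbut-3-en-2-yl)benzaldehyde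
Conditions: MOMCl (2.2 equiv), K2CO3, acetone, 0 °C → rt
Reagents that add atoms: chloromethyl methyl ether, COCCl
Why: In this selective O-alkylation the OH wedged between the formyl group and the tertiary alkyl group is locked in the chelate and shielded, so the weak base lets only the 4-OH and 6-OH react.

**Step 12**
Reactants: 16 2-hydroxy-4,6-bis(methoxymethoxy)-3-(2-methylbut-3-en-2-yl)benzaldehyde
Product: 17 2-(allyloxy)-4,6-bis(methoxymethoxy)-3-(2-methylbut-3-en-2-yl)benzaldehyde
Conditions: allyl bromide, K2CO3, DMF, 60 °C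
Reagents that add atoms: allyl bromide, C=CCBr
Why: Williamson etherification with a small electrophile works on hindered 3-tert-alkylsalicylaldehydes and marks the future furan oxygen with a group orthogonal to MOM.

**Step 13**
Reactants: 17 2-(allyloxy)-4,6-bis(methoxymethoxy)-3-(2-methylbut-3-en-2-yl)benzaldehyde
Product: 18 2-(allyloxy)-1-(2-methoxyethenyl)-4,6-bis(methoxymethoxy)-3-(2-methylbut-3-en-2-yl)benzene (E/Z mixture)
Conditions: Ph3P(CH2OMe)Cl (1.6 equiv), KOtBu (1.5 equiv), THF, 0 °C → rt
Reagents that add atoms: (methoxymethyl)triphenylphosphonium chloride, COC[P+](c1ccccc1)(c1ccccc1)c1ccccc1.[Cl-]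
Why: Wittig methoxymethylenation is reliable for 2,6-dialkoxybenzaldehydes, and the E/Z ratio is irrelevant because the double bond is hydrolysed next.

**Step 14**
Reactants: 18 2-(allyloxy)-1-(2-methoxyethenyl)-4,6-bis(methoxymethoxy)-3-(2-methylbut-3-en-2-yl)benzene
Product: 19 2-ArA-acetaldehyde
Conditions: 1 M aq HCl/THF 1:4, rt, TLC control
Reagents that add atoms: water, O
Why: Enol ether hydrolysis by C-protonation of the electron-rich styryl ether is much faster in dilute acid at room temperature than cleavage of formaldehyde-type aryl MOM acetals.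

**Step 15**
Reactants: 19 2-ArA-acetaldehyde
Product: 20 2-ArA-acetic acid
Conditions: NaClO2, NaH2PO4, 2-methyl-2-butene (excess), t-BuOH/H2O, rt
Reagents that add atoms: sodium chlorite, [Na+].[O-]Cl=O
Why: Pinnick oxidation at buffered pH turns the aldehyde into the acid while the scavenger removes HOCl before it can attack the arene or the terminal alkenes.

**Step 16**
Reactants: 20 2-ArA-acetic acid
Product: 21 allyl 2-ArA-acetate (fragment A)
Conditions: allyl bromide, K2CO3, DMF, rt
Reagents that add atoms: allyl bromide, C=CCBr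
Why: Carboxylate SN2 alkylation gives the allyl ester, which can later be removed together with the aryl allyl ether under neutral conditions.

**Step 17**
Reactants: 21 allyl 2-ArA-acetate; 11 3,5-bis(methoxymethoxy)-2,6-bis(3-methylbut-2-en-1-yl)benzaldehyde
Product: 23 allyl 2-ArA-3-ArB-3-hydroxypropanoate (mixture of racemic diastereomers), via lithium enolate 22 (not isolated)
Conditions: LiN(iPr)2 (1.1 equiv), THF, −78 °C; 11, −78 °C; AcOH quench at −78 °C
Reagents that add atoms: none
Why: The intermolecular ester-enolate aldol addition joins the fragments at the future C2–C3 bond, because the nearly planar 2,6-disubstituted aldehyde stays open to attack from its faces, the cold quench forestalls retro-aldol and ester-enolate [3,3] shift, and both new stereocentres are erased in steps 18 to 20.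

**Step 18**
Reactants: 23 allyl 2-ArA-3-ArB-3-hydroxypropanoate
Product: 24 allyl 2-ArA-3-ArB-3-oxopropanoate (racemic, enolisable)
Conditions: Dess–Martin periodinane, CH2Cl2, rt
Reagents that add atoms: none
Why: Dess–Martin oxidation of the hindered benzylic carbinol runs without base, so no retro-aldol can occur and both diastereomers converge on one β-keto ester.

**Step 19**
Reactants: 24 allyl 2-ArA-3-ArB-3-oxopropanoate
Product: 27 1-ArB-2-[2-hydroxy-4,6-bis(methoxymethoxy)-3-(2-methylbut-3-en-2-yl)phenyl]ethan-1-one, via keto acid 25 (not isolated), via allyl ether ketone 26 (not isolated)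
Conditions: Pd(PPh3)4 (5 mol %), morpholine (10 equiv), THF, rt → 45 °C
Reagents that add atoms: none
Why: In this Tsuji–Trost deallylation zerovalent palladium ionises the allyl ester first, the α-aryl β-keto acid loses CO2, the aryl allyl ether is cleaved next, and excess morpholine traps both allyl units so that no C-allylation occurs.

**Step 20**
Reactants: 27 1-ArB-2-[2-hydroxy-4,6-bis(methoxymethoxy)-3-(2-methylbut-3-en-2-yl)phenyl]ethan-1-one
Product: 29 2-ArB-4,6-bis(methoxymethoxy)-7-(2-methylbut-3-en-2-yl)benzofuran, via cyclic hemiketal 28 (not isolated)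
Conditions: PPTS (0.2 equiv), 4 Å molecular sieves, toluene, 80 °C
Reagents that add atoms: none
Why: In this acid-catalysed cyclodehydration the single free phenol, which sits next to the 1,1-dimethylallyl group, adds to the ketone and the hemiketal loses water, which fixes the 7-substituted regioisomer under conditions too mild and too dry to cleave MOM ethers.

**Step 21**
Reactants: 29 2-ArB-4,6-bis(methoxymethoxy)-7-(2-methylbut-3-en-2-yl)benzofuran
Product: 30 2-[3,5-dihydroxy-2,6-bis(3-methylbut-2-en-1-yl)phenyl]-7-(2-methylbut-3-en-2-yl)benzofuran-4,6-diol (target)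
Conditions: 3 M aq HCl/MeOH 1:10, 40 °C, Ar, stopped at full conversion
Reagents that add atoms: none
Why: Acetal solvolysis of the four MOM groups in methanol is faster than protonation of the alkenes, as is common practice for o-prenylated phenols, and no stereocentre is involved.

## Compound list

| No. | Name | SMILES | Role |
|---|---|---|---|
| 1 | methyl 3,5-dihydroxybenzoate | COC(=O)c1cc(O)cc(O)c1 | starting material |
| 2 | methyl 3,5-bis(methoxymethoxy)benzoate | COCOc1cc(OCOC)cc(C(=O)OC)c1 | intermediate |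
| 3 | [3,5-bis(methoxymethoxy)phenyl]methanol | COCOc1cc(CO)cc(OCOC)c1 | intermediate |
| 4 | [2,6-dibromo-3,5-bis(methoxymethoxy)phenyl]methanol | COCOc1cc(OCOC)c(Br)c(CO)c1Br | intermediate |
| 5 | {[2,6-dibromo-3,5-bis(methoxymethoxy)phenyl]methoxy}triisopropylsilane | COCOc1cc(OCOC)c(Br)c(CO[Si](C(C)C)(C(C)C)C(C)C)c1Br | intermediate |
| 6 | aryllithium from 5 (Li in place of one Br) | [Li]c1c(OCOC)cc(OCOC)c(Br)c1CO[Si](C(C)C)(C(C)C)C(C)C | intermediate |
| 7 | {[2-bromo-3,5-bis(methoxymethoxy)-6-(3-methylbut-2-en-1-yl)phenyl]methoxy}triisopropylsilane | CC(C)=CCc1c(OCOC)cc(OCOC)c(Br)c1CO[Si](C(C)C)(C(C)C)C(C)C | intermediate |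
| 8 | aryllithium from 7 (Li in place of Br) | [Li]c1c(OCOC)cc(OCOC)c(CC=C(C)C)c1CO[Si](C(C)C)(C(C)C)C(C)C | intermediate |
| 9 | {[3,5-bis(methoxymethoxy)-2,6-bis(3-methylbut-2-en-1-yl)phenyl]methoxy}triisopropylsilane | CC(C)=CCc1c(OCOC)cc(OCOC)c(CC=C(C)C)c1CO[Si](C(C)C)(C(C)C)C(C)C | intermediate |
| 10 | [3,5-bis(methoxymethoxy)-2,6-bis(3-methylbut-2-en-1-yl)phenyl]methanol | CC(C)=CCc1c(OCOC)cc(OCOC)c(CC=C(C)C)c1CO | intermediate |
| 11 | 3,5-bis(methoxymethoxy)-2,6-bis(3-methylbut-2-en-1-yl)benzaldehyde (fragment B) | CC(C)=CCc1c(OCOC)cc(OCOC)c(CC=C(C)C)c1C=O | intermediate |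
| 12 | 2,4,6-trihydroxybenzaldehyde | O=Cc1c(O)cc(O)cc1O | starting material |
| 13 | 2,6-dihydroxy-4-[(3-methylbut-2-en-1-yl)oxy]benzaldehyde | CC(C)=CCOc1cc(O)c(C=O)c(O)c1 | intermediate |
| 14 | ortho-dienone, 2,6-dihydroxy-3-(2-methylbut-3-en-2-yl)-4-oxocyclohexa-1,5-diene-1-carbaldehyde (racemic, transient) | C=CC(C)(C)C1C(=O)C=C(O)C(C=O)=C1O | intermediate |
| 15 | 2,4,6-trihydroxy-3-(2-methylbut-3-en-2-yl)benzaldehyde | C=CC(C)(C)c1c(O)cc(O)c(C=O)c1O | intermediate |
| 16 | 2-hydroxy-4,6-bis(methoxymethoxy)-3-(2-methylbut-3-en-2-yl)benzaldehyde | C=CC(C)(C)c1c(OCOC)cc(OCOC)c(C=O)c1O | intermediate |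
| 17 | 2-(allyloxy)-4,6-bis(methoxymethoxy)-3-(2-methylbut-3-en-2-yl)benzaldehyde | C=CCOc1c(C=O)c(OCOC)cc(OCOC)c1C(C)(C)C=C | intermediate |
| 18 | 2-(allyloxy)-1-(2-methoxyethenyl)-4,6-bis(methoxymethoxy)-3-(2-methylbut-3-en-2-yl)benzene (E/Z mixture) | C=CCOc1c(C=COC)c(OCOC)cc(OCOC)c1C(C)(C)C=C | intermediate |
| 19 | 2-ArA-acetaldehyde | C=CCOc1c(CC=O)c(OCOC)cc(OCOC)c1C(C)(C)C=C | intermediate |
| 20 | 2-ArA-acetic acid | C=CCOc1c(CC(=O)O)c(OCOC)cc(OCOC)c1C(C)(C)C=C | intermediate |
| 21 | allyl 2-ArA-acetate (fragment A) | C=CCOC(=O)Cc1c(OCC=C)c(C(C)(C)C=C)c(OCOC)cc1OCOC | intermediate |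
| 22 | lithium enolate of 21 | C=CCOC(O[Li])=Cc1c(OCC=C)c(C(C)(C)C=C)c(OCOC)cc1OCOC | intermediate |
| 23 | allyl 2-ArA-3-ArB-3-hydroxypropanoate (mixture of racemic diastereomers) | C=CCOC(=O)C(C(O)c1c(CC=C(C)C)c(OCOC)cc(OCOC)c1CC=C(C)C)c1c(OCC=C)c(C(C)(C)C=C)c(OCOC)cc1OCOC | intermediate |
| 24 | allyl 2-ArA-3-ArB-3-oxopropanoate (racemic) | C=CCOC(=O)C(C(=O)c1c(CC=C(C)C)c(OCOC)cc(OCOC)c1CC=C(C)C)c1c(OCC=C)c(C(C)(C)C=C)c(OCOC)cc1OCOC | intermediate |
| 25 | 2-ArA-3-ArB-3-oxopropanoic acid (racemic) | OC(=O)C(C(=O)c1c(CC=C(C)C)c(OCOC)cc(OCOC)c1CC=C(C)C)c1c(OCC=C)c(C(C)(C)C=C)c(OCOC)cc1OCOC | intermediate |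
| 26 | 2-ArA-1-ArB-ethan-1-one | C=CCOc1c(CC(=O)c2c(CC=C(C)C)c(OCOC)cc(OCOC)c2CC=C(C)C)c(OCOC)cc(OCOC)c1C(C)(C)C=C | intermediate |
| 27 | 1-ArB-2-[2-hydroxy-4,6-bis(methoxymethoxy)-3-(2-methylbut-3-en-2-yl)phenyl]ethan-1-one | C=CC(C)(C)c1c(O)c(CC(=O)c2c(CC=C(C)C)c(OCOC)cc(OCOC)c2CC=C(C)C)c(OCOC)cc1OCOC | intermediate |
| 28 | 2-ArB-2-hydroxy-4,6-bis(methoxymethoxy)-7-(2-methylbut-3-en-2-yl)-2,3-dihydrobenzofuran (racemic hemiketal) | C=CC(C)(C)c1c(OCOC)cc(OCOC)c2c1OC(O)(c1c(CC=C(C)C)c(OCOC)cc(OCOC)c1CC=C(C)C)C2 | intermediate |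
| 29 | 2-ArB-4,6-bis(methoxymethoxy)-7-(2-methylbut-3-en-2-yl)benzofuran | C=CC(C)(C)c1c(OCOC)cc(OCOC)c2cc(-c3c(CC=C(C)C)c(OCOC)cc(OCOC)c3CC=C(C)C)oc12 | intermediate |
| 30 | 2-[3,5-dihydroxy-2,6-bis(3-methylbut-2-en-1-yl)phenyl]-7-(2-methylbut-3-en-2-yl)benzofuran-4,6-diol (achiral) | C=CC(C)(C)c1c(O)cc(O)c2cc(-c3c(CC=C(C)C)c(O)cc(O)c3CC=C(C)C)oc12 | target |

## Step count and risks

- **Total step count:** 21.
- **Longest linear sequence:** 13 steps. This holds for both branches: steps 1–8 then 17–21 from 1, and steps 9–16 then 17–21 from 12.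
- **Steps most likely to fail:** 17, 10 and 21.

**Step 17 (aldol between two di-ortho-substituted partners).** The adduct is crowded and the stabilised ester enolate may add slowly or revert.

The fallback sets out from 20 (with 11) and comes back at 25. It drops the ester and uses the far more nucleophilic carboxylic acid dianion (Ivanov reaction).
- Acid 20 is treated with iPrMgCl (2.2 equiv, THF, 0 °C → rt) to give the bis(chloromagnesium) enediolate of 2-ArA-acetic acid F3.
- This adds to 11 through a chelated chair transition state. The magnesium aldolate-carboxylate chelate resists retro-aldol and gives 2-ArA-3-ArB-3-hydroxypropanoic acid F4.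
- Dess–Martin oxidation of this hydroxy acid gives keto acid 25, which loses CO2 to 26.
- The single remaining aryl allyl ether is then removed under the conditions of step 19 to reach 27.

**Step 10 (Claisen shift with two free chelated phenols).** The product may cyclise onto the new vinyl group, undergo the abnormal Claisen isomerisation, or the polyhydroxy aldehyde may degrade.

The fallback sets out from 13 and comes back at 15. It takes the free phenols out of the pericyclic step.
- Compound 13 is capped with MOMCl/NaH in DMF to give 2,6-bis(methoxymethoxy)-4-[(3-methylbut-2-en-1-yl)oxy]benzaldehyde F1.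
- This compound is still symmetric and para-blocked. It is rearranged thermally in N,N-diethylaniline at 190 °C to 4-hydroxy-2,6-bis(methoxymethoxy)-3-(2-methylbut-3-en-2-yl)benzaldehyde F2.
- The two MOM groups ortho to the formyl group are the most labile ones. They are taken off with dilute HCl in MeOH at rt to give 15.

**Step 21 (four MOM groups removed with Brønsted acid next to two o-prenylphenol units).** Chroman formation is the danger.

The fallback sets out from 29 and comes back at 30. It replaces solvolysis by a trans-protection so that no free o-prenylphenol ever meets acid.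
- Et3SiOTf and 2,2'-bipyridyl in MeCN at 0 °C convert the aryl MOM ethers directly into silyl ethers. This gives 2-[3,5-bis(triethylsilyloxy)-2,6-bis(3-methylbut-2-en-1-yl)phenyl]-7-(2-methylbut-3-en-2-yl)-4,6-bis(triethylsilyloxy)benzofuran F5.
- This tetra-silyl ether is cleaved with Bu4NF buffered with AcOH in THF at 0 °C to give 30.

## Further compounds

F1 | step 10 | 2,6-bis(methoxymethoxy)-4-[(3-methylbut-2-en-1-yl)oxy]benzaldehyde | CC(C)=CCOc1cc(OCOC)c(C=O)c(OCOC)c1
F2 | step 10 | 4-hydroxy-2,6-bis(methoxymethoxy)-3-(2-methylbut-3-en-2-yl)benzaldehyde | C=CC(C)(C)c1c(O)cc(OCOC)c(C=O)c1OCOC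
F3 | step 17 | bis(chloromagnesium) enediolate of 2-ArA-acetic acid | C=CCOc1c(C=C(O[Mg]Cl)O[Mg]Cl)c(OCOC)cc(OCOC)c1C(C)(C)C=C
F4 | step 17 | 2-ArA-3-ArB-3-hydroxypropanoic acid (racemic diastereomers) | OC(=O)C(C(O)c1c(CC=C(C)C)c(OCOC)cc(OCOC)c1CC=C(C)C)c1c(OCC=C)c(C(C)(C)C=C)c(OCOC)cc1OCOC
F5 | step 21 | 2-[3,5-bis(triethylsilyloxy)-2,6-bis(3-methylbut-2-en-1-yl)phenyl]-7-(2-methylbut-3-en-2-yl)-4,6-bis(triethylsilyloxy)benzofuran | C=CC(C)(C)c1c(O[Si](CC)(CC)CC)cc(O[Si](CC)(CC)CC)c2cc(-c3c(CC=C(C)C)c(O[Si](CC)(CC)CC)cc(O[Si](CC)(CC)CC)c3CC=C(C)C)oc12
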